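The cyclohexane ring A (C6–C11 in spiro[5.5] numbering: C6 spiro, C7 aryl, C8 methyl, C9 aryl, C10 methyl, C11 ethyl) is disconnected at C10–C11. The vicinal methyl (C10) and ethyl (C11) groups are read as the hydrogenated form of a 1-methylidene-2-vinylcyclohexane, the retron of an Alder-ene cycloisomerisation. A ruthenium-catalysed cycloisomerisation of a 1,7-enyne therefore closes ring A and sets C11 in one operation. The precursor is an open-chain ketone: quaternary C6 sits in a Birch-derived 2,5-dimethoxycyclohexa-2,5-diene (latent dienone ring B) and bears a propenyl group, and C9 is a propargylic aryl stereocentre. The C7 and C8 substituents follow on the ring.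

Key step: step 8

Assumption: the sense of induction of the (R)-prolinol ether auxiliary (step 2) and of the (S)-bisphosphine (step 6) is taken as drawn; if either is opposite, the mirror-image auxiliary or ligand is used.

Step 1
Reactants: 1 2,5-dimethoxybenzoyl chloride; 2 (R)-2-(methoxymethyl)pyrrolidine
Product: 3 (2,5-dimethoxyphenyl)[(2R)-2-(methoxymethyl)pyrrolidin-1-yl]methanone
Conditions: Et3N, CH2Cl2, 0 °C to rt
Reagents that add atoms: none
Why: N-acylation of the secondary amine by the acid chloride (amide formation) installs the chiral auxiliary; no new stereocentre is formed.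

Step 2
Reactants: 3 (2,5-dimethoxyphenyl)[(2R)-2-(methoxymethyl)pyrrolidin-1-yl]methanone
Product: 5 [(1S)-2,5-dimethoxy-1-(prop-2-en-1-yl)cyclohexa-2,5-dien-1-yl][(2R)-2-(methoxymethyl)pyrrolidin-1-yl]methanone, via potassium dienolate 4 (not isolated)
Conditions: K, NH3(l), THF, t-BuOH (1 equiv), −78 °C; then CH2=CHCH2Br, −78 °C
Reagents that add atoms: allyl bromide, C=CCBr
Why: Birch reduction–alkylation: reduction and protonation para to the amide give the amide dienolate, whose potassium ion is chelated by the enolate oxygen and the auxiliary ether oxygen, so allyl bromide should attack the ring carbon from the face away from the pyrrolidine substituent and set the quaternary stereocentre (later spiro C6).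

Step 3
Reactants: 5 [(1S)-2,5-dimethoxy-1-(prop-2-en-1-yl)cyclohexa-2,5-dien-1-yl][(2R)-2-(methoxymethyl)pyrrolidin-1-yl]methanone
Product: 6 1-[(1S)-2,5-dimethoxy-1-(prop-2-en-1-yl)cyclohexa-2,5-dien-1-yl]ethan-1-one
Conditions: MeLi, THF, −78 to 0 °C; H2O
Reagents that add atoms: methyllithium, [Li]C
Why: Addition of methyllithium to the chelating tertiary amide should stop at the ketone stage after hydrolytic work-up (ketone synthesis from an amide) and release the auxiliary; the stereocentre is untouched.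

Step 4
Reactants: 6 1-[(1S)-2,5-dimethoxy-1-(prop-2-en-1-yl)cyclohexa-2,5-dien-1-yl]ethan-1-one
Product: 7 1-[(1S)-2,5-dimethoxy-1-[(1E)-prop-1-en-1-yl]cyclohexa-2,5-dien-1-yl]ethan-1-one
Conditions: RuHCl(CO)(PPh3)3 (cat.), toluene, 80 °C
Reagents that add atoms: none
Why: Ruthenium hydride-catalysed olefin isomerisation (hydrometalation/β-hydride elimination) should move the terminal double bond one position to the (E)-propenyl group; the quaternary carbon stops further migration and the trisubstituted enol ethers react far more slowly.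

Step 5
Reactants: 7 1-[(1S)-2,5-dimethoxy-1-[(1E)-prop-1-en-1-yl]cyclohexa-2,5-dien-1-yl]ethan-1-one; 8 2,4,5-trimethoxybenzaldehyde
Product: 10 (2E)-1-[(1S)-2,5-dimethoxy-1-[(1E)-prop-1-en-1-yl]cyclohexa-2,5-dien-1-yl]-3-(2,4,5-trimethoxyphenyl)prop-2-en-1-one, via aldol adduct 9 (not isolated)
Conditions: KOH, MeOH, THF, 40 °C
Reagents that add atoms: none
Why: Claisen–Schmidt condensation: the ketone can enolise only at its methyl group, the aldehyde has no α-hydrogen, and E1cB dehydration of the aldol should give the (E)-enone.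

Step 6
Reactants: 10 (2E)-1-[(1S)-2,5-dimethoxy-1-[(1E)-prop-1-en-1-yl]cyclohexa-2,5-dien-1-yl]-3-(2,4,5-trimethoxyphenyl)prop-2-en-1-one
Product: 11 (3S)-1-[(1S)-2,5-dimethoxy-1-[(1E)-prop-1-en-1-yl]cyclohexa-2,5-dien-1-yl]-3-(2,4,5-trimethoxyphenyl)-5-[tri(propan-2-yl)silyl]pent-4-yn-1-one
Conditions: [Rh(OAc)(C2H4)2]2 (cat.), (S)-DTBM-SEGPHOS, HC≡CSi(iPr)3, 1,4-dioxane, 80 °C
Reagents that add atoms: (triisopropylsilyl)acetylene, C#C[Si](C(C)C)(C(C)C)C(C)C
Why: Rhodium-catalysed asymmetric conjugate alkynylation: an alkynylrhodium species adds 1,4 to the s-cis enone and the rhodium enolate is protonated by the alkyne; the chiral bisphosphine controls the new propargylic stereocentre (later C9), and the bulky silyl group suppresses alkyne dimerisation.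

Step 7
Reactants: 11 (3S)-1-[(1S)-2,5-dimethoxy-1-[(1E)-prop-1-en-1-yl]cyclohexa-2,5-dien-1-yl]-3-(2,4,5-trimethoxyphenyl)-5-[tri(propan-2-yl)silyl]pent-4-yn-1-one
Product: 12 (3R)-1-[(1S)-2,5-dimethoxy-1-[(1E)-prop-1-en-1-yl]cyclohexa-2,5-dien-1-yl]-3-(2,4,5-trimethoxyphenyl)pent-4-yn-1-one
Conditions: Bu4NF, AcOH, THF, 0 °C
Reagents that add atoms: none
Why: Fluoride-induced protodesilylation of the alkynylsilane, buffered with acetic acid so that the propargylic benzylic position does not isomerise to an allene; the descriptor changes only because the priorities change.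

Step 8
Reactants: 12 (3R)-1-[(1S)-2,5-dimethoxy-1-[(1E)-prop-1-en-1-yl]cyclohexa-2,5-dien-1-yl]-3-(2,4,5-trimethoxyphenyl)pent-4-yn-1-one
Product: 13 (6S,9R,11R)-11-ethenyl-1,4-dimethoxy-10-methylidene-9-(2,4,5-trimethoxyphenyl)spiro[5.5]undeca-1,4-dien-7-one
Conditions: [CpRu(MeCN)3]PF6 (10 mol%), acetone, rt
Reagents that add atoms: none
Why: The cationic CpRu fragment binds the alkyne and the propenyl alkene and couples them by oxidative cyclometalation, which forms the C10–C11 bond; β-hydride elimination from the allylic methyl group and C–H reductive elimination then release the 1,4-diene, an overall intramolecular Alder-ene reaction. The closest known reaction type is the ruthenium-catalysed cycloisomerisation of 1,7-enynes to 1-methylidene-2-vinylcyclohexanes. Ring A closes in the 6-exo-dig mode with respect to the alkyne and the 6-exo-trig mode with respect to the alkene, so the two distal carbons end up outside the ring as methylidene and vinyl groups. The new stereocentre C11 is controlled by the existing C9 centre through a chair-like transition state in which the C9 aryl group and the C11 substituent are both equatorial (1,3-cis); C6 is untouched. The step needs chemoselectivity for the 1,2-disubstituted propenyl alkene over the two trisubstituted enol ether alkenes of ring B, secured by its lower substitution, and 1,4- over 1,3-diene formation, secured by the metallacycle, in which only the methyl hydrogens are placed for β-hydride elimination.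

Step 9
Reactants: 13 (6S,9R,11R)-11-ethenyl-1,4-dimethoxy-10-methylidene-9-(2,4,5-trimethoxyphenyl)spiro[5.5]undeca-1,4-dien-7-one
Product: 14 (6S,9R,10R,11R)-11-ethyl-1,4-dimethoxy-10-methyl-9-(2,4,5-trimethoxyphenyl)spiro[5.5]undeca-1,4-dien-7-one
Conditions: H2 (3 atm), RhCl(PPh3)3 (cat.), benzene/EtOH, rt
Reagents that add atoms: none
Why: Homogeneous hydrogenation with the monovalent rhodium catalyst should reduce the vinyl and the 1,1-disubstituted exocyclic alkene but not the trisubstituted enol ethers; hydrogen should add to the C10 methylidene from the face opposite the flanking equatorial C9 aryl and C11 ethyl groups and the axial arm of ring B, so the new C10 methyl is axial and cis to both neighbours.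

Step 10
Reactants: 14 (6S,9R,10R,11R)-11-ethyl-1,4-dimethoxy-10-methyl-9-(2,4,5-trimethoxyphenyl)spiro[5.5]undeca-1,4-dien-7-one
Product: 16 (6S,8R,9S,10S,11R)-11-ethyl-1,4-dimethoxy-8,10-dimethyl-9-(2,4,5-trimethoxyphenyl)spiro[5.5]undeca-1,4-dien-7-one, via lithium enolate 15 (not isolated)
Conditions: LiN(iPr)2, THF, −78 °C; MeI, −78 to 0 °C
Reagents that add atoms: iodomethane, CI
Why: Enolate alkylation at C8, the only enolisable position because the other α-carbon is the spiro centre; the methyl group should enter anti to the neighbouring C9 aryl group, although C8 becomes trigonal again in step 11.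

Step 11
Reactants: 16 (6S,8R,9S,10S,11R)-11-ethyl-1,4-dimethoxy-8,10-dimethyl-9-(2,4,5-trimethoxyphenyl)spiro[5.5]undeca-1,4-dien-7-one
Product: 18 (6S,9S,10S,11R)-11-ethyl-1,4-dimethoxy-8,10-dimethyl-9-(2,4,5-trimethoxyphenyl)spiro[5.5]undeca-1,4,7-trien-7-yl trifluoromethanesulfonate, via potassium enolate 17 (not isolated)
Conditions: KN(SiMe3)2, THF, −78 °C; PhNTf2, −78 °C to rt
Reagents that add atoms: N-phenylbis(trifluoromethanesulfonimide), O=S(=O)(N(c1ccccc1)S(=O)(=O)C(F)(F)F)C(F)(F)F
Why: O-Sulfonylation of the only possible enolate gives the tetrasubstituted alkenyl triflate (enol triflate formation); no stereocentre is formed.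

Step 12
Reactants: 18 (6S,9S,10S,11R)-11-ethyl-1,4-dimethoxy-8,10-dimethyl-9-(2,4,5-trimethoxyphenyl)spiro[5.5]undeca-1,4,7-trien-7-yl trifluoromethanesulfonate
Product: 19 (6S,9S,10S,11R)-11-ethyl-1,4-dimethoxy-8,10-dimethyl-3-oxo-9-(2,4,5-trimethoxyphenyl)spiro[5.5]undeca-1,4,7-trien-7-yl trifluoromethanesulfonate
Conditions: Rh2(cap)4 (cap = caprolactamate, 1 mol%), t-BuOOH (aq.), K2CO3, CH2Cl2, rt
Reagents that add atoms: tert-butyl hydroperoxide, CC(C)(C)OO
Why: Allylic oxidation by a tert-butylperoxyl radical chain: the doubly allylic methylene between the two enol ethers has the weakest C–H bond and should be converted into the ketone, which unveils the 2,5-dimethoxycyclohexadienone of ring B; at this stage C6 carries only a vinylic and a secondary alkyl carbon, so the ring radical has no easy fragmentation path.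

Step 13
Reactants: 19 (6S,9S,10S,11R)-11-ethyl-1,4-dimethoxy-8,10-dimethyl-3-oxo-9-(2,4,5-trimethoxyphenyl)spiro[5.5]undeca-1,4,7-trien-7-yl trifluoromethanesulfonate; 20 (2,4,5-trimethoxyphenyl)boronic acid
Product: 21 (6R,9S,10S,11R)-11-ethyl-1,4-dimethoxy-8,10-dimethyl-7,9-bis(2,4,5-trimethoxyphenyl)spiro[5.5]undeca-1,4,7-trien-3-one
Conditions: Pd(OAc)2 (cat.), SPhos, K3PO4, toluene/H2O, 80 °C
Reagents that add atoms: none
Why: Suzuki–Miyaura coupling of the alkenyl triflate with the arylboronic acid, the bulky electron-rich biarylphosphine promoting oxidative addition and transmetalation at the hindered position; no stereocentre is formed (the C6 descriptor changes by priority only).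

Step 14
Reactants: 21 (6R,9S,10S,11R)-11-ethyl-1,4-dimethoxy-8,10-dimethyl-7,9-bis(2,4,5-trimethoxyphenyl)spiro[5.5]undeca-1,4,7-trien-3-one
Product: 22 tatanan B, (6S,7R,8R,9S,10S,11R)-11-ethyl-1,4-dimethoxy-8,10-dimethyl-7,9-bis(2,4,5-trimethoxyphenyl)spiro[5.5]undeca-1,4-dien-3-one
Conditions: Et3SiH, CF3CO2H, CH2Cl2, −20 to 0 °C
Reagents that add atoms: none
Why: Ionic hydrogenation: protonation at C8 gives the tertiary benzylic cation at C7, the conformer with equatorial C8 methyl being favoured because an axial methyl would clash 1,3-diaxially with the axial C10 methyl, and the silane should deliver hydride axially from the face opposite the axial arm of ring B, which places the C7 aryl group equatorial and sets C7 and C8 trans.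

Compound list
1 | 2,5-dimethoxybenzoyl chloride | COc1ccc(OC)c(c1)C(Cl)=O | starting material
2 | (R)-2-(methoxymethyl)pyrrolidine | COC[C@H]1CCCN1 | starting material
3 | (2,5-dimethoxyphenyl)[(2R)-2-(methoxymethyl)pyrrolidin-1-yl]methanone | COc1ccc(OC)c(c1)C(=O)N1CCC[C@@H]1COC | intermediate
4 | potassium (2,5-dimethoxycyclohexa-2,5-dien-1-ylidene)[(2R)-2-(methoxymethyl)pyrrolidin-1-yl]methanolate (amide dienolate) | [K+].[O-]C(=C1C=C(OC)CC=C1OC)N1CCC[C@@H]1COC | intermediate
5 | [(1S)-2,5-dimethoxy-1-(prop-2-en-1-yl)cyclohexa-2,5-dien-1-yl][(2R)-2-(methoxymethyl)pyrrolidin-1-yl]methanone | O=C(N1CCC[C@@H]1COC)[C@@]2(CC=C)C=C(OC)CC=C2OC | intermediate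
6 | 1-[(1S)-2,5-dimethoxy-1-(prop-2-en-1-yl)cyclohexa-2,5-dien-1-yl]ethan-1-one | CC(=O)[C@@]1(CC=C)C=C(OC)CC=C1OC | intermediate
7 | 1-[(1S)-2,5-dimethoxy-1-[(1E)-prop-1-en-1-yl]cyclohexa-2,5-dien-1-yl]ethan-1-one | CC(=O)[C@@]1(/C=C/C)C=C(OC)CC=C1OC | intermediate
8 | 2,4,5-trimethoxybenzaldehyde | COc1cc(OC)c(OC)cc1C=O | starting material
9 | 1-[(1S)-2,5-dimethoxy-1-[(1E)-prop-1-en-1-yl]cyclohexa-2,5-dien-1-yl]-3-hydroxy-3-(2,4,5-trimethoxyphenyl)propan-1-one (aldol adduct, both carbinol epimers) | OC(CC(=O)[C@@]1(/C=C/C)C=C(OC)CC=C1OC)c1cc(OC)c(OC)cc1OC | intermediate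
10 | (2E)-1-[(1S)-2,5-dimethoxy-1-[(1E)-prop-1-en-1-yl]cyclohexa-2,5-dien-1-yl]-3-(2,4,5-trimethoxyphenyl)prop-2-en-1-one | O=C(/C=C/c1cc(OC)c(OC)cc1OC)[C@@]1(/C=C/C)C=C(OC)CC=C1OC | intermediate
11 | (3S)-1-[(1S)-2,5-dimethoxy-1-[(1E)-prop-1-en-1-yl]cyclohexa-2,5-dien-1-yl]-3-(2,4,5-trimethoxyphenyl)-5-[tri(propan-2-yl)silyl]pent-4-yn-1-one | CC(C)[Si](C(C)C)(C(C)C)C#C[C@H](c1cc(OC)c(OC)cc1OC)CC(=O)[C@@]1(/C=C/C)C=C(OC)CC=C1OC | intermediate
12 | (3R)-1-[(1S)-2,5-dimethoxy-1-[(1E)-prop-1-en-1-yl]cyclohexa-2,5-dien-1-yl]-3-(2,4,5-trimethoxyphenyl)pent-4-yn-1-one (same spatial arrangement at C3 as in 11) | C#C[C@H](c1cc(OC)c(OC)cc1OC)CC(=O)[C@@]1(/C=C/C)C=C(OC)CC=C1OC | intermediate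
13 | (6S,9R,11R)-11-ethenyl-1,4-dimethoxy-10-methylidene-9-(2,4,5-trimethoxyphenyl)spiro[5.5]undeca-1,4-dien-7-one (vinyl and aryl cis) | C=C[C@@H]1C(=C)[C@H](c2cc(OC)c(OC)cc2OC)CC(=O)[C@]12C=C(OC)CC=C2OC | intermediate
14 | (6S,9R,10R,11R)-11-ethyl-1,4-dimethoxy-10-methyl-9-(2,4,5-trimethoxyphenyl)spiro[5.5]undeca-1,4-dien-7-one (ethyl, methyl and aryl all cis) | CC[C@@H]1[C@H](C)[C@H](c2cc(OC)c(OC)cc2OC)CC(=O)[C@]12C=C(OC)CC=C2OC | intermediate
15 | lithium enolate of 14 (C7–C8 enolate) | [Li+].CC[C@@H]1[C@H](C)[C@H](c2cc(OC)c(OC)cc2OC)C=C([O-])[C@]12C=C(OC)CC=C2OC | intermediate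
16 | (6S,8R,9S,10S,11R)-11-ethyl-1,4-dimethoxy-8,10-dimethyl-9-(2,4,5-trimethoxyphenyl)spiro[5.5]undeca-1,4-dien-7-one (C8 methyl trans to the C9 aryl; C9 and C10 spatially as in 14) | CC[C@@H]1[C@H](C)[C@H](c2cc(OC)c(OC)cc2OC)[C@@H](C)C(=O)[C@]12C=C(OC)CC=C2OC | intermediate
17 | potassium enolate of 16 (C7–C8 enolate) | [K+].CC[C@@H]1[C@H](C)[C@H](c2cc(OC)c(OC)cc2OC)C(C)=C([O-])[C@]12C=C(OC)CC=C2OC | intermediate
18 | (6S,9S,10S,11R)-11-ethyl-1,4-dimethoxy-8,10-dimethyl-9-(2,4,5-trimethoxyphenyl)spiro[5.5]undeca-1,4,7-trien-7-yl trifluoromethanesulfonate | CC[C@@H]1[C@H](C)[C@H](c2cc(OC)c(OC)cc2OC)C(C)=C(OS(=O)(=O)C(F)(F)F)[C@]12C=C(OC)CC=C2OC | intermediate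
19 | (6S,9S,10S,11R)-11-ethyl-1,4-dimethoxy-8,10-dimethyl-3-oxo-9-(2,4,5-trimethoxyphenyl)spiro[5.5]undeca-1,4,7-trien-7-yl trifluoromethanesulfonate | CC[C@@H]1[C@H](C)[C@H](c2cc(OC)c(OC)cc2OC)C(C)=C(OS(=O)(=O)C(F)(F)F)[C@]12C=C(OC)C(=O)C=C2OC | intermediate
20 | (2,4,5-trimethoxyphenyl)boronic acid | COc1cc(OC)c(OC)cc1B(O)O | starting material
21 | (6R,9S,10S,11R)-11-ethyl-1,4-dimethoxy-8,10-dimethyl-7,9-bis(2,4,5-trimethoxyphenyl)spiro[5.5]undeca-1,4,7-trien-3-one (C6 spatially as in 19) | CC[C@@H]1[C@H](C)[C@H](c2cc(OC)c(OC)cc2OC)C(C)=C(c2cc(OC)c(OC)cc2OC)[C@]12C=C(OC)C(=O)C=C2OC | intermediate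
22 | tatanan B, (6S,7R,8R,9S,10S,11R)-11-ethyl-1,4-dimethoxy-8,10-dimethyl-7,9-bis(2,4,5-trimethoxyphenyl)spiro[5.5]undeca-1,4-dien-3-one | CC[C@@H]1[C@H](C)[C@H](c2cc(OC)c(OC)cc2OC)[C@@H](C)[C@H](c2cc(OC)c(OC)cc2OC)[C@]12C=C(OC)C(=O)C=C2OC | target

Total step count: 14. Longest linear sequence: 14 steps (1 to 22).

The step most likely to fail is the key step 8. The electron-rich aryl ring may sequester the cationic ruthenium as an arene complex, a ring B enol ether alkene may be engaged instead of the propenyl group, or β-hydride elimination toward the ring may give the conjugated 1,3-diene. The fallback sets out from 12 and uses a zerovalent-palladium-catalysed reductive cyclisation (Pd2(dba)3·CHCl3, P(o-tolyl)3, AcOH, Et3SiH, benzene). Hydropalladation of the alkyne, carbopalladation of the propenyl group across the same C10–C11 bond and hydride capture would give (6S,9R,11R)-11-ethyl-1,4-dimethoxy-10-methylidene-9-(2,4,5-trimethoxyphenyl)spiro[5.5]undeca-1,4-dien-7-one F4. Hydrogenation of its methylidene group under the conditions of step 9 comes back to the route at 14.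

The second is step 3, where methyllithium may fail to add to the hindered α-quaternary amide, or may deprotonate instead. The fallback sets out from 5. Reduction with LiH2NBH3 would give [(1R)-2,5-dimethoxy-1-(prop-2-en-1-yl)cyclohexa-2,5-dien-1-yl]methanol F1, and oxidation (SO3·pyridine, DMSO, Et3N) would give (1S)-2,5-dimethoxy-1-(prop-2-en-1-yl)cyclohexa-2,5-diene-1-carbaldehyde F2. Addition of MeMgBr would give 1-[(1R)-2,5-dimethoxy-1-(prop-2-en-1-yl)cyclohexa-2,5-dien-1-yl]ethan-1-ol F3, and a second oxidation of the same kind comes back to the route at 6.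

The third is step 13, where oxidative addition and transmetalation at the tetrasubstituted triflate next to the spiro centre may be too slow, so that protodeboronation of the ortho-substituted boronic acid or hydrolysis of the triflate takes over. The fallback sets out from 16. Addition of the organocerium reagent made from 1-bromo-2,4,5-trimethoxybenzene, n-BuLi and CeCl3 would give the tertiary alcohol 11-ethyl-1,4-dimethoxy-8,10-dimethyl-7,9-bis(2,4,5-trimethoxyphenyl)spiro[5.5]undeca-1,4-dien-7-ol F5 (C7 aryl equatorial, other centres as in 16). Dehydration toward C8 with (methoxycarbonylsulfamoyl)triethylammonium hydroxide inner salt would give 11-ethyl-1,4-dimethoxy-8,10-dimethyl-7,9-bis(2,4,5-trimethoxyphenyl)spiro[5.5]undeca-1,4,7-triene F6 (centres as in 18). The allylic oxidation of step 12 applied to this triene comes back to the route at 21.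

Further compounds
F1 | step 3 | [(1R)-2,5-dimethoxy-1-(prop-2-en-1-yl)cyclohexa-2,5-dien-1-yl]methanol | OC[C@@]1(CC=C)C=C(OC)CC=C1OC
F2 | step 3 | (1S)-2,5-dimethoxy-1-(prop-2-en-1-yl)cyclohexa-2,5-diene-1-carbaldehyde | O=C[C@@]1(CC=C)C=C(OC)CC=C1OC
F3 | step 3 | 1-[(1R)-2,5-dimethoxy-1-(prop-2-en-1-yl)cyclohexa-2,5-dien-1-yl]ethan-1-ol (both carbinol epimers) | CC(O)[C@@]1(CC=C)C=C(OC)CC=C1OC
F4 | step 8 | (6S,9R,11R)-11-ethyl-1,4-dimethoxy-10-methylidene-9-(2,4,5-trimethoxyphenyl)spiro[5.5]undeca-1,4-dien-7-one | CC[C@@H]1C(=C)[C@H](c2cc(OC)c(OC)cc2OC)CC(=O)[C@]12C=C(OC)CC=C2OC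
F5 | step 13 | 11-ethyl-1,4-dimethoxy-8,10-dimethyl-7,9-bis(2,4,5-trimethoxyphenyl)spiro[5.5]undeca-1,4-dien-7-ol (C7 aryl equatorial, other centres as in 16) | CC[C@@H]1[C@H](C)[C@H](c2cc(OC)c(OC)cc2OC)[C@@H](C)[C@](O)(c2cc(OC)c(OC)cc2OC)[C@]12C=C(OC)CC=C2OC
F6 | step 13 | 11-ethyl-1,4-dimethoxy-8,10-dimethyl-7,9-bis(2,4,5-trimethoxyphenyl)spiro[5.5]undeca-1,4,7-triene (centres as in 18) | CC[C@@H]1[C@H](C)[C@H](c2cc(OC)c(OC)cc2OC)C(C)=C(c2cc(OC)c(OC)cc2OC)[C@]12C=C(OC)CC=C2OC
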